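**Plan**
1. First cut: O1–C8a of the pyran ring. Ring A is then a plain 3,4,5-trimethoxybenzyl group whose two ortho carbons (future C5 and C8a) are equivalent, each para to a methoxy group and six atoms from the hydroxyl oxygen; ring B, as a quinone, cannot be oxidised further.
2. Second cut: the two C=O groups of ring B go back to the para pair of methyl ethers of a 2,3,4,5-tetramethoxyphenyl ring.
3. Third cut: C3–C4 (enolate benzylation), with C2 traced back to the carbonyl of an arylacetyl imide.
4. Forward: ring B acid (bromination, methoxylation) → imide → C3–C4 bond → primary alcohol → ring B oxidised to the quinone → pyran ring closed last by dehydrogenative C–H/O–H coupling on ring A.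
5. Stereochemistry: the only stereocentre (C3, S) is set in the Evans alkylation by (S)-4-benzyloxazolidin-2-one and no later step touches it.

Key step: step 7

Remark: chroman numbering is used (O1, C2, C3, C4, C4a, C5–C8, C8a; ring A is the benzo ring, ring B the quinone, its positions primed). The stereocentre of the given structure is read as S, and compounds 1, 4 and 7 are taken as commercial.

Step 1
Reactants: 1 2-(3,4,5-trimethoxyphenyl)acetic acid
Product: 2 2-(2-bromo-3,4,5-trimethoxyphenyl)acetic acid
Conditions: NBS (1.05 equiv), MeCN, 0 °C → rt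
Reagents that add atoms: N-bromosuccinimide, O=C1CCC(=O)N1Br
Why: Electrophilic aromatic bromination should take one of the two equivalent free ring positions, each ortho and para to methoxy groups, and so places a leaving group where the fourth oxygen of ring B is needed.

Step 2
Reactants: 2 2-(2-bromo-3,4,5-trimethoxyphenyl)acetic acid
Product: 3 2-(2,3,4,5-tetramethoxyphenyl)acetic acid
Conditions: NaOMe (6 equiv), CuBr (15 mol%), MeOH–DMF, 110 °C; acidic work-up
Reagents that add atoms: NaOMe, [Na+].[O-]C
Why: Copper-catalysed Ullmann-type methoxylation of an aryl bromide with NaOMe is the usual way from 2-bromo-3,4,5-trimethoxyarenes to 2,3,4,5-tetramethoxyarenes, and the carboxylate should be carried through unchanged.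

Step 3
Reactants: 3 2-(2,3,4,5-tetramethoxyphenyl)acetic acid; 4 (S)-4-benzyloxazolidin-2-one
Product: 6 (S)-4-benzyl-3-[2-(2,3,4,5-tetramethoxyphenyl)acetyl]oxazolidin-2-one, via mixed pivalic anhydride 5 (not isolated)
Conditions: PivCl, Et3N, THF, −20 °C; then LiCl, 4, −20 °C → rt
Reagents that add atoms: pivaloyl chloride, CC(C)(C)C(Cl)=O (its atoms are held in 5 only)
Why: N-Acylation of the oxazolidinone through the mixed pivalic anhydride with LiCl/Et3N is a standard entry to Evans imides from arylacetic acids and forms no stereocentre.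

Step 4
Reactants: 6 (S)-4-benzyl-3-[2-(2,3,4,5-tetramethoxyphenyl)acetyl]oxazolidin-2-one; 7 5-(bromomethyl)-1,2,3-trimethoxybenzene (3,4,5-trimethoxybenzyl bromide)
Product: 9 (S)-4-benzyl-3-[(S)-2-(2,3,4,5-tetramethoxyphenyl)-3-(3,4,5-trimethoxyphenyl)propanoyl]oxazolidin-2-one, via sodium Z-enolate 8 (not isolated)
Conditions: NaN(SiMe3)2 (1.05 equiv), THF, −78 °C; then 7, −78 → −40 °C
Reagents that add atoms: NaN(SiMe3)2, C[Si](C)(C)[N-][Si](C)(C)C.[Na+] (its sodium is held in 8 only)
Why: Evans asymmetric alkylation: the chelated sodium Z-enolate should be attacked by the benzylic bromide on the face opposite the benzyl group at C4 of the auxiliary, which for the (S)-auxiliary gives the (S)-configured α-carbon, the future C3 (the aryl group outranks the new CH2Ar group).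

Step 5
Reactants: 9 (S)-4-benzyl-3-[(S)-2-(2,3,4,5-tetramethoxyphenyl)-3-(3,4,5-trimethoxyphenyl)propanoyl]oxazolidin-2-one
Product: 10 (S)-2-(2,3,4,5-tetramethoxyphenyl)-3-(3,4,5-trimethoxyphenyl)propan-1-ol
Conditions: LiBH4, MeOH (1 equiv), THF, 0 °C
Reagents that add atoms: none
Why: Reductive cleavage of the imide with LiBH4 (hydride attack at the exocyclic carbonyl) should give the primary alcohol without epimerisation of the α-aryl centre and return the auxiliary.

Step 6
Reactants: 10 (S)-2-(2,3,4,5-tetramethoxyphenyl)-3-(3,4,5-trimethoxyphenyl)propan-1-ol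
Product: 11 (S)-5-[1-hydroxy-3-(3,4,5-trimethoxyphenyl)propan-2-yl]-2,3-dimethoxycyclohexa-2,5-diene-1,4-dione
Conditions: (NH4)2Ce(NO3)6 (2.5 equiv), MeCN–H2O 2:1, 0 °C, short reaction time
Reagents that add atoms: water, O
Why: Oxidative demethylation with tetravalent cerium: ring B, with its para pair of methoxy groups at C2'/C5', should be oxidised to the radical cation, take up water at the two ipso carbons and lose methanol to give the para-quinone, while ring A, which has no para pair of oxygens and is harder to oxidise, and the stereocentre are left alone.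

Step 7
Reactants: 11 (S)-5-[1-hydroxy-3-(3,4,5-trimethoxyphenyl)propan-2-yl]-2,3-dimethoxycyclohexa-2,5-diene-1,4-dione
Product: 12 abruquinone B, (S)-2,3-dimethoxy-5-(6,7,8-trimethoxychroman-3-yl)cyclohexa-2,5-diene-1,4-dione
Conditions: PhI(OCOCF3)2 (1.0 equiv, added slowly), CH2Cl2–(CF3)2CHOH, −30 °C, dark; NaHCO3 quench
Reagents that add atoms: none
Why: PhI(OCOCF3)2 in (CF3)2CHOH should take one electron from ring A, the only oxidisable π-system left once ring B is a quinone, to give an arene radical cation; the primary hydroxyl adds to the ortho carbon (future C8a, para to the future C6 methoxy group), and a second one-electron oxidation with loss of the C8a proton restores the arene, a net dehydrogenative C–H/O–H coupling that forms O1–C8a. The closest known reaction type is the hypervalent-iodine (also anodic or peroxydisulfate) oxidative cyclisation of 3-arylpropan-1-ols to chromans through arene radical cations. The pyran ring closes in a 6-endo mode onto the C4a–C8a edge of the arene. No stereocentre is formed, and C3 should stay S because no bond to it is made or broken and the medium is not basic. The step needs site selectivity and a stop at the chroman stage: the quinone is electron-poor and could reach the hydroxyl only by a strained 5-endo closure, C8a is para to a coplanar methoxy group whereas the ipso carbon C4a is para only to the twisted central one, the two ortho C–H positions are equivalent by the local symmetry of the 3,4,5-trimethoxyphenyl ring, and one equivalent of oxidant added slowly in the cold limits further oxidation of the product.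

**Compound list**
1 | 2-(3,4,5-trimethoxyphenyl)acetic acid | COc1cc(CC(=O)O)cc(OC)c1OC | starting material
2 | 2-(2-bromo-3,4,5-trimethoxyphenyl)acetic acid | COc1cc(CC(=O)O)c(Br)c(OC)c1OC | intermediate
3 | 2-(2,3,4,5-tetramethoxyphenyl)acetic acid | COc1cc(CC(=O)O)c(OC)c(OC)c1OC | intermediate
4 | (S)-4-benzyloxazolidin-2-one | O=C1N[C@@H](Cc2ccccc2)CO1 | starting material
5 | 2-(2,3,4,5-tetramethoxyphenyl)acetic pivalic anhydride | COc1cc(CC(=O)OC(=O)C(C)(C)C)c(OC)c(OC)c1OC | intermediate (not isolated)
6 | (S)-4-benzyl-3-[2-(2,3,4,5-tetramethoxyphenyl)acetyl]oxazolidin-2-one | COc1cc(CC(=O)N2[C@@H](Cc3ccccc3)COC2=O)c(OC)c(OC)c1OC | intermediate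
7 | 5-(bromomethyl)-1,2,3-trimethoxybenzene | COc1cc(CBr)cc(OC)c1OC | starting material
8 | sodium Z-enolate of 6 | [Na+].[O-]/C(=C\c1cc(OC)c(OC)c(OC)c1OC)N1[C@@H](Cc2ccccc2)COC1=O | intermediate (not isolated)
9 | (S)-4-benzyl-3-[(S)-2-(2,3,4,5-tetramethoxyphenyl)-3-(3,4,5-trimethoxyphenyl)propanoyl]oxazolidin-2-one | COc1cc(C[C@H](C(=O)N2[C@@H](Cc3ccccc3)COC2=O)c2cc(OC)c(OC)c(OC)c2OC)cc(OC)c1OC | intermediate
10 | (S)-2-(2,3,4,5-tetramethoxyphenyl)-3-(3,4,5-trimethoxyphenyl)propan-1-ol | COc1cc(C[C@H](CO)c2cc(OC)c(OC)c(OC)c2OC)cc(OC)c1OC | intermediate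
11 | (S)-5-[1-hydroxy-3-(3,4,5-trimethoxyphenyl)propan-2-yl]-2,3-dimethoxycyclohexa-2,5-diene-1,4-dione | COc1cc(C[C@H](CO)C2=CC(=O)C(OC)=C(OC)C2=O)cc(OC)c1OC | intermediate
12 | abruquinone B, (S)-2,3-dimethoxy-5-(6,7,8-trimethoxychroman-3-yl)cyclohexa-2,5-diene-1,4-dione | COC1=C(OC)C(=O)C([C@H]2COc3c(cc(OC)c(OC)c3OC)C2)=CC1=O | target

**Count**
Total steps: 7. Longest linear sequence: 7 steps (1 → 12); 4 and 7 enter as bought materials.

**Steps most likely to fail**

Step 7. The process at risk is further one-electron oxidation of the newly formed, more electron-rich ring A (demethylation or reopening of the pyran ring). A second risk is attack of the hydroxyl at the ipso carbon C4a, with spirocyclisation. The fallback sets out from 11 and comes back at 12; it forms the same O1–C8a bond by a two-electron copper-catalysed coupling instead of a radical cation. NBS in MeCN at 0 °C should brominate one of the two equivalent ortho positions of ring A, the quinone being inert, to give (S)-5-[1-(2-bromo-3,4,5-trimethoxyphenyl)-3-hydroxypropan-2-yl]-2,3-dimethoxycyclohexa-2,5-diene-1,4-dione F1. Na2S2O4 in EtOAc–H2O reduces the quinone to (S)-5-[1-(2-bromo-3,4,5-trimethoxyphenyl)-3-hydroxypropan-2-yl]-2,3-dimethoxybenzene-1,4-diol F2. BnBr and K2CO3 in DMF benzylate both phenols and leave the primary alcohol, giving (S)-2-[2,5-bis(benzyloxy)-3,4-dimethoxyphenyl]-3-(2-bromo-3,4,5-trimethoxyphenyl)propan-1-ol F3. Intramolecular Ullmann etherification (CuI, 3,4,7,8-tetramethyl-1,10-phenanthroline, Cs2CO3, toluene, 100 °C) closes the pyran ring to (S)-3-[2,5-bis(benzyloxy)-3,4-dimethoxyphenyl]-6,7,8-trimethoxychroman F4. Hydrogenolysis (H2, Pd/C, EtOAc) gives (S)-2,3-dimethoxy-5-(6,7,8-trimethoxychroman-3-yl)benzene-1,4-diol F5, which Ag2O in Et2O oxidises to 12.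

Step 6. The process at risk is loss of chemoselectivity: oxidation of ring A, fragmentation of the β-aryl alcohol at the radical-cation stage, or loss of the wrong pair of methyl groups to give an ortho-quinone. The fallback sets out from 10 and comes back at 11. TBSCl and imidazole in DMF mask the alcohol as (S)-tert-butyldimethyl[2-(2,3,4,5-tetramethoxyphenyl)-3-(3,4,5-trimethoxyphenyl)propoxy]silane F6. Anodic oxidation (carbon anode, KOH/MeOH, 0 °C, undivided cell, charge limited to two electrons per molecule) adds methoxide to the para pair C2'/C5' of ring B, which fixes the para-quinone pattern, and gives the quinone bis(dimethyl ketal) (S)-tert-butyl[2-(3,3,4,5,6,6-hexamethoxycyclohexa-1,4-dien-1-yl)-3-(3,4,5-trimethoxyphenyl)propoxy]dimethylsilane F7. Aqueous CF3CO2H in THF then hydrolyses both ketals and the silyl ether to 11.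

Step 2. The process at risk is delivery of oxygen by the ortho carboxylate itself (copper-mediated lactonisation and reopening), so that a phenol is formed instead of the methyl ether, together with reductive loss of bromine. The fallback sets out from 2 and comes back at 3 and uses that pathway on purpose. Aqueous NaOH with catalytic CuSO4 at reflux replaces bromine by hydroxyl to give 2-(2-hydroxy-3,4,5-trimethoxyphenyl)acetic acid F8, which closes on acidification to 5,6,7-trimethoxybenzofuran-2(3H)-one F9. F9 reopens in excess aqueous NaOH to the phenoxide carboxylate, Me2SO4 methylates the phenoxide, and acidification gives 3.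

**Further compounds**
F1 | step 7 | (S)-5-[1-(2-bromo-3,4,5-trimethoxyphenyl)-3-hydroxypropan-2-yl]-2,3-dimethoxycyclohexa-2,5-diene-1,4-dione | COc1cc(C[C@H](CO)C2=CC(=O)C(OC)=C(OC)C2=O)c(Br)c(OC)c1OC
F2 | step 7 | (S)-5-[1-(2-bromo-3,4,5-trimethoxyphenyl)-3-hydroxypropan-2-yl]-2,3-dimethoxybenzene-1,4-diol | COc1cc(C[C@H](CO)c2cc(O)c(OC)c(OC)c2O)c(Br)c(OC)c1OC
F3 | step 7 | (S)-2-[2,5-bis(benzyloxy)-3,4-dimethoxyphenyl]-3-(2-bromo-3,4,5-trimethoxyphenyl)propan-1-ol | COc1cc(C[C@H](CO)c2cc(OCc3ccccc3)c(OC)c(OC)c2OCc4ccccc4)c(Br)c(OC)c1OC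
F4 | step 7 | (S)-3-[2,5-bis(benzyloxy)-3,4-dimethoxyphenyl]-6,7,8-trimethoxychroman | COc1c(OC)c(OCc2ccccc2)c([C@H]2COc3c(cc(OC)c(OC)c3OC)C2)cc1OCc1ccccc1
F5 | step 7 | (S)-2,3-dimethoxy-5-(6,7,8-trimethoxychroman-3-yl)benzene-1,4-diol | COc1c(OC)c(O)c([C@H]2COc3c(cc(OC)c(OC)c3OC)C2)cc1O
F6 | step 6 | (S)-tert-butyldimethyl[2-(2,3,4,5-tetramethoxyphenyl)-3-(3,4,5-trimethoxyphenyl)propoxy]silane | COc1cc(C[C@H](CO[Si](C)(C)C(C)(C)C)c2cc(OC)c(OC)c(OC)c2OC)cc(OC)c1OC
F7 | step 6 | (S)-tert-butyl[2-(3,3,4,5,6,6-hexamethoxycyclohexa-1,4-dien-1-yl)-3-(3,4,5-trimethoxyphenyl)propoxy]dimethylsilane | COc1cc(C[C@H](CO[Si](C)(C)C(C)(C)C)C2=CC(OC)(OC)C(OC)=C(OC)C2(OC)OC)cc(OC)c1OC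
F8 | step 2 | 2-(2-hydroxy-3,4,5-trimethoxyphenyl)acetic acid | COc1cc(CC(=O)O)c(O)c(OC)c1OC
F9 | step 2 | 5,6,7-trimethoxybenzofuran-2(3H)-one | COc1cc2CC(=O)Oc2c(OC)c1OC
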